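Both N–C(=O) bonds of the symmetric urea are cut back to one benzylamine, and its benzene ring (rings A and B of the target are identical; C1 carries the CH2N carbon) is traced to a saturated six-membered carbocycle. Everything rests on the neighbouring oxygen-bearing carbons C4 and C5 of that ring: reductive acyloin coupling of the two ester carbons of dimethyl 3-methylhexanedioate forges the C4–C5 bond and closes the carbocycle in one operation, delivering an enediol bis(trimethylsilyl) ether. The precursor is an open-chain diester whose branch carbon is the future C1 and whose methyl group becomes the benzylic carbon; bromine later aromatizes the ring and fills C2, C3 and C6.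

Key step: step 2

Remark: the target has no stereocentre and the methyl-bearing centre of 1 is erased on aromatisation in step 3, so the (R)-acid is used only as the usual commercial form and the racemate would serve identically.

Step 1
Reactants: 1 (3R)-3-methylhexanedioic acid [(R)-3-methyladipic acid]; 2 methanol
Product: 3 dimethyl (3R)-3-methylhexanedioate
Conditions: MeOH (solvent), H2SO4 (cat.), reflux
Reagents that add atoms: methanol, CO
Why: Fischer esterification driven by excess methanol should convert both carboxyl groups, and the stereocentre, which is not alpha to either carbonyl, cannot epimerise.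

Step 2
Reactants: 3 dimethyl (3R)-3-methylhexanedioate; 4 chlorotrimethylsilane; 5 sodium (Na)
Product: 7 (4R)-4-methyl-1,2-bis(trimethylsilyloxy)cyclohex-1-ene, via disodium (4R)-4-methylcyclohex-1-ene-1,2-diolate 6 (not isolated)
Conditions: Na (4.2 equiv, dispersion), Me3SiCl (4.5 equiv), toluene, reflux, N2, slow addition of 3; filtration, distillation
Reagents that add atoms: chlorotrimethylsilane, C[Si](C)(C)Cl
Why: Sodium transfers one electron to each ester carbonyl, the two ketyl radical anions combine carbon to carbon, and the coupled dialkoxide expels both methoxides and takes up two further electrons at the metal surface, so that the ring emerges as disodium enediolate 6, which Me3SiCl silylates on both oxygens to give 7. The closest known reaction type is the Rühlmann (Me3SiCl-trapped) acyloin condensation of adipic esters to 1,2-bis(trimethylsilyloxy)cyclohexenes. The six-membered carbocycle closes by intramolecular ketyl–ketyl coupling of the two chain-terminal ester carbons, which become C1 and C2 of 7 and later C4 and C5 of the target ring. No stereocentre is created and the remote methyl-bearing centre is not touched. The step needs reductive coupling to win over base-induced Dieckmann cyclisation to a cyclopentanone keto ester; Me3SiCl present from the start turns each methoxide into neutral MeOSiMe3 so that no alkoxide base builds up, and slow addition of 3 to the sodium keeps the coupling intramolecular.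

Step 3
Reactants: 7 (4R)-4-methyl-1,2-bis(trimethylsilyloxy)cyclohex-1-ene; 8 bromine
Product: 10 3,4,6-tribromo-5-methylbenzene-1,2-diol (3,5,6-tribromo-4-methylcatechol), via (4R)-4-methylcyclohexane-1,2-dione 9 (not isolated)
Conditions: Br2 (1.0 equiv), CH2Cl2, −30 °C; then AcOH, Br2 (4.2 equiv), dark, 20 → 60 °C; aq. NaHSO3 work-up
Reagents that add atoms: bromine, BrBr
Why: Bromine adds to the electron-rich enediol ether and two Me3SiBr leave to give dione 9 (the known oxidation of acyloin bis-silyl ethers), whose diosphenol tautomer is then brominated at an alpha carbon, loses HBr and tautomerises to the catechol level (brominative aromatisation of cyclohexane-1,2-diones), while electrophilic aromatic substitution fills the three open ring positions, so that every ordering of these events should converge on 10 with loss of the stereocentre.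

Step 4
Reactants: 10 3,4,6-tribromo-5-methylbenzene-1,2-diol; 11 iodomethane
Product: 12 1,2,4-tribromo-5,6-dimethoxy-3-methylbenzene (2,3,6-tribromo-4,5-dimethoxytoluene)
Conditions: MeI (3 equiv), K2CO3, DMF, 40 °C, N2
Reagents that add atoms: iodomethane, CI
Why: Williamson O-methylation of the acidic, bromine-flanked catechol (SN2 of both phenoxides on MeI) should be clean because the fully substituted ring offers no site for C-alkylation.

Step 5
Reactants: 12 1,2,4-tribromo-5,6-dimethoxy-3-methylbenzene; 13 N-bromosuccinimide
Product: 14 2,3,6-tribromo-4,5-dimethoxybenzyl bromide [1,2,4-tribromo-3-(bromomethyl)-5,6-dimethoxybenzene]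
Conditions: NBS (1.05 equiv), AIBN (cat.), PhCF3, 85 °C
Reagents that add atoms: N-bromosuccinimide, O=C1CCC(=O)N1Br
Why: Wohl–Ziegler radical bromination can only attack the single benzylic methyl group because the ring carries no hydrogen, as in the side-chain bromination of polybromotoluenes, and one equivalent of NBS limits dibromination.

Step 6
Reactants: 14 2,3,6-tribromo-4,5-dimethoxybenzyl bromide; 15 sodium azide (NaN3); 16 triphenylphosphine
Product: 19 (2,3,6-tribromo-4,5-dimethoxyphenyl)methanamine, via 2,3,6-tribromo-4,5-dimethoxybenzyl azide 17 (not isolated), via N-(2,3,6-tribromo-4,5-dimethoxybenzyl)-P,P,P-triphenylphosphine imide 18 (not isolated)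
Conditions: NaN3 (1.2 equiv), DMF, 25 °C; then PPh3 (1.3 equiv), THF/H2O, 50 °C
Reagents that add atoms: sodium azide, [Na+].[N-]=[N+]=[N-]
Why: SN2 displacement of the primary benzylic bromide by azide followed by Staudinger reduction (PPh3 forms iminophosphorane 18 with loss of N2, and water hydrolyses it) is a non-hydrogenative route to the primary amine that should leave the three aryl bromides intact.

Step 7
Reactants: 19 (2,3,6-tribromo-4,5-dimethoxyphenyl)methanamine (2 equiv); 20 1,1'-carbonyldiimidazole
Product: 22 1,3-bis(2,3,6-tribromo-4,5-dimethoxybenzyl)urea, via N-(2,3,6-tribromo-4,5-dimethoxybenzyl)-1H-imidazole-1-carboxamide 21 (not isolated)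
Conditions: CDI (0.5 equiv), THF, 25 → 60 °C
Reagents that add atoms: 1,1'-carbonyldiimidazole, O=C(n1ccnc1)n1ccnc1
Why: Carbonylation of a primary amine with CDI gives carbamoylimidazole 21, from which a second amine displaces imidazole on warming, and half an equivalent of CDI should enforce the symmetrical urea.

Step 8
Reactants: 22 1,3-bis(2,3,6-tribromo-4,5-dimethoxybenzyl)urea
Product: 23 1,3-bis(2,3,6-tribromo-4,5-dihydroxybenzyl)urea (target)
Conditions: BBr3 (8 equiv), CH2Cl2, −78 → 20 °C; ice-water quench
Reagents that add atoms: none
Why: BBr3 ether cleavage (O–B complexation, then bromide attack at methyl) should free all four phenols while the urea is only complexed and released on hydrolysis, the aryl bromides are inert, and a cold aqueous rather than alcoholic quench avoids benzylic solvolysis.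

Compound list
1 | (3R)-3-methylhexanedioic acid [(R)-3-methyladipic acid] | OC(=O)C[C@H](C)CCC(=O)O | starting material
2 | methanol | CO | starting material
3 | dimethyl (3R)-3-methylhexanedioate | COC(=O)C[C@H](C)CCC(=O)OC | intermediate
4 | chlorotrimethylsilane | C[Si](C)(C)Cl | starting material
5 | sodium (Na) | [Na] | starting material
6 | disodium (4R)-4-methylcyclohex-1-ene-1,2-diolate | C[C@@H]1CCC([O-])=C([O-])C1.[Na+].[Na+] | intermediate (not isolated)
7 | (4R)-4-methyl-1,2-bis(trimethylsilyloxy)cyclohex-1-ene | C[C@@H]1CCC(O[Si](C)(C)C)=C(O[Si](C)(C)C)C1 | intermediate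
8 | bromine | BrBr | starting material
9 | (4R)-4-methylcyclohexane-1,2-dione | C[C@@H]1CCC(=O)C(=O)C1 | intermediate (not isolated)
10 | 3,4,6-tribromo-5-methylbenzene-1,2-diol | Cc1c(Br)c(O)c(O)c(Br)c1Br | intermediate
11 | iodomethane | CI | starting material
12 | 1,2,4-tribromo-5,6-dimethoxy-3-methylbenzene | Cc1c(Br)c(OC)c(OC)c(Br)c1Br | intermediate
13 | N-bromosuccinimide | O=C1CCC(=O)N1Br | starting material
14 | 2,3,6-tribromo-4,5-dimethoxybenzyl bromide | BrCc1c(Br)c(OC)c(OC)c(Br)c1Br | intermediate
15 | sodium azide (NaN3) | [Na+].[N-]=[N+]=[N-] | starting material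
16 | triphenylphosphine | c1ccc(cc1)P(c1ccccc1)c1ccccc1 | starting material
17 | 2,3,6-tribromo-4,5-dimethoxybenzyl azide | [N-]=[N+]=NCc1c(Br)c(OC)c(OC)c(Br)c1Br | intermediate (not isolated)
18 | N-(2,3,6-tribromo-4,5-dimethoxybenzyl)-P,P,P-triphenylphosphine imide | c1ccc(cc1)P(=NCc1c(Br)c(OC)c(OC)c(Br)c1Br)(c1ccccc1)c1ccccc1 | intermediate (not isolated)
19 | (2,3,6-tribromo-4,5-dimethoxyphenyl)methanamine | NCc1c(Br)c(OC)c(OC)c(Br)c1Br | intermediate
20 | 1,1'-carbonyldiimidazole | O=C(n1ccnc1)n1ccnc1 | starting material
21 | N-(2,3,6-tribromo-4,5-dimethoxybenzyl)-1H-imidazole-1-carboxamide | O=C(NCc1c(Br)c(OC)c(OC)c(Br)c1Br)n1ccnc1 | intermediate (not isolated)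
22 | 1,3-bis(2,3,6-tribromo-4,5-dimethoxybenzyl)urea | O=C(NCc1c(Br)c(OC)c(OC)c(Br)c1Br)NCc1c(Br)c(OC)c(OC)c(Br)c1Br | intermediate
23 | 1,3-bis(2,3,6-tribromo-4,5-dihydroxybenzyl)urea | O=C(NCc1c(Br)c(O)c(O)c(Br)c1Br)NCc1c(Br)c(O)c(O)c(Br)c1Br | target

Total step count: 8
Longest linear sequence: 8 steps (1 → 3 → 7 → 10 → 12 → 14 → 19 → 22 → 23)

Steps most likely to fail

Step 2 (key step). If methoxide is not scavenged fast enough (moist Me3SiCl, coated sodium), base-induced Claisen-type cyclisation and intermolecular ketyl coupling to oligomers may overtake the ring closure. The fallback sets out from diester 3 and forms the same ring bond at the aldehyde oxidation level. LiAlH4 in THF should give (3R)-3-methylhexane-1,6-diol F1, and double Swern oxidation should give (3R)-3-methylhexanedial F2, which is used at once. SmI2-mediated intramolecular pinacol coupling (THF, t-BuOH, −78 °C) should then close the ring to (4R)-4-methylcyclohexane-1,2-diol F3, whose diol configuration is immaterial. Swern oxidation of both carbinols comes back to the route at dione 9, which enters the second stage of step 3 (Br2, AcOH).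

Step 3. The sequence may stall at partly brominated, non-aromatised diketone stages through incomplete loss of HBr, or excess bromine may over-oxidise the catechol. The fallback sets out from 7 and separates the three events. One equivalent of Br2 alone should stop at dione 9, which is isolated. Catalytic dehydrogenation over Pd/C in refluxing diglyme should give 4-methylbenzene-1,2-diol F4, and ordinary electrophilic tribromination (Br2, AcOH, 20 °C) comes back to the route at 10.

Step 8. The Lewis-acid-complexed urea may ionise at the benzylic C–N bond, since each benzylic carbon is para to an oxygen, or cleavage of the four hindered methyl ethers may be incomplete. The fallback sets out from amine 19 and cleaves the ethers before the urea exists, the protonated nitrogen being no leaving group. BBr3 in CH2Cl2 should give 4-(aminomethyl)-3,5,6-tribromobenzene-1,2-diol hydrobromide F5. Transient silylation of both phenols with Me3SiCl/Et3N in MeCN should give [2,3,6-tribromo-4,5-bis(trimethylsilyloxy)phenyl]methanamine F6. CDI (0.5 equiv) should join two molecules to 1,3-bis[2,3,6-tribromo-4,5-bis(trimethylsilyloxy)benzyl]urea F7, and dilute aqueous acid removes the silyl groups, coming back to the route at target 23.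

Further compounds
F1 | step 2 | (3R)-3-methylhexane-1,6-diol | OCC[C@H](C)CCCO
F2 | step 2 | (3R)-3-methylhexanedial | O=CC[C@H](C)CCC=O
F3 | step 2 | (4R)-4-methylcyclohexane-1,2-diol (mixture at the two carbinol centres) | C[C@@H]1CCC(O)C(O)C1
F4 | step 3 | 4-methylbenzene-1,2-diol | Cc1ccc(O)c(O)c1
F5 | step 8 | 4-(aminomethyl)-3,5,6-tribromobenzene-1,2-diol hydrobromide | NCc1c(Br)c(O)c(O)c(Br)c1Br.Br
F6 | step 8 | [2,3,6-tribromo-4,5-bis(trimethylsilyloxy)phenyl]methanamine | NCc1c(Br)c(O[Si](C)(C)C)c(O[Si](C)(C)C)c(Br)c1Br
F7 | step 8 | 1,3-bis[2,3,6-tribromo-4,5-bis(trimethylsilyloxy)benzyl]urea | O=C(NCc1c(Br)c(O[Si](C)(C)C)c(O[Si](C)(C)C)c(Br)c1Br)NCc1c(Br)c(O[Si](C)(C)C)c(O[Si](C)(C)C)c(Br)c1Br
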